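## Analysis of the target

- Target 17 is a (2S)-flavanone. Ring A (C4a, C5 to C8, C8a) is a phloroglucinol-type benzene with hydroxyls on C5 and C7 and an (E)-geranyl chain on C6. Ring C is the dihydropyranone O1–C2–C3–C4(=O). Ring B, on C2, is a 3′-methoxy-4′,5′-dihydroxyphenyl group.
- The only stereocentre is C2. It is benzylic, bonded to O1 and β to the C4 carbonyl, so base erases it by retro-oxa-Michael opening of ring C. The free 4′-hydroxyl para to C2 makes this easier.
- The same ring-opened form has two hydroxyls ortho to the ketone. A route through it therefore also loses the distinction between the 6-geranyl and the 8-geranyl series. Placing the chain on C6, between O5 and O7 and para to C8a, is the main constitutional problem.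
- The side chain carries two trisubstituted alkenes. They rule out hydrogenolysis and strong electrophiles, can cyclise onto O5 or O7 under strong acid, and the C2″=C3″ geometry must stay E. The catechol of ring B is prone to oxidation.
- The feature used here is the C2–C1′ bond, which joins ring C to ring B at the stereocentre. Cutting it leaves a flat, achiral 6-geranylchromone and an arylboron reagent.
- Both benzene rings are 1,2,3-trisubstituted arenes whose linking atom (C8a–O1 of ring A, C1′ of ring B) sits at the one sterically open position. The difficulty is to control C2, the C6 regiochemistry and a mild endgame together in few steps.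

## Retrosynthetic reasoning

**17 from 16.** The four phenols are released last from the tetrakis(methoxymethyl) ether 16. Methoxymethyl groups are chosen because they direct the metalation that places the geranyl chain and are stable to the organometallic steps. They leave under dilute acid, where C2 is configurationally stable and the 4′-oxygen stays protected until the end.

**16 from 11 and 15 (key disconnection).** The C2–C1′ bond is cut. It is the only bond that both joins the two halves and ends at the stereocentre. The precursors are chromone 11 and boronic acid 15. The forward step is a rhodium-catalysed enantioselective 1,4-addition that sets C2 by catalyst control under near-neutral conditions. Ring C stays closed throughout, so neither C2 nor the C6/C8 assignment can scramble through a ring-opened enone.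

**11 from 10, 9 and 8.** The pyranone ring is cut at O1–C2 and C3–C4. Chromone 11 comes from the terminal ynone 10 by 6-endo addition of the phenol, 10 from carbinol 9 by oxidation, and 9 from salicylaldehyde 8 by ethynyl addition. In 8 the only free hydroxyl is the one that must become O1, so the closure can give only the 6-geranyl isomer.

**8 from 7.** The formyl carbon (the later C4) is removed from phenol 7. In 7 the two positions ortho to the hydroxyl are equivalent by symmetry and the para position carries the chain. The forward ortho-formylation therefore has no regiochemical choice.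

**7 from 6 and 5.** The C–O bond at the later C8a is cut. In arene 5 this carbon is the only C–H not flanked by a substituent. Sterically governed iridium-catalysed C–H borylation to 6 followed by oxidation puts the oxygen there and nowhere else.

**5 from 4, 3 and 2; 2 from 1.** The aryl–allyl bond is cut. Aryllithium 4, formed from 2 between the two directing acetal oxygens, is allylated by geranyl bromide 3 at its primary carbon, which keeps the E geometry. Compound 2 is the bis-acetal of resorcinol 1.

**15 from 14, 13 and 12.** The C–B bond of ring B is cut. In 13 the carbon para to the central oxygen is again the only unhindered C–H. Electrophilic substitution cannot reach it, but C–H borylation can, giving 14 and then 15. Compound 13 is the bis-acetal of 3-methoxycatechol 12.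

## Alternatives that were turned down

**Alternative 1:** the textbook route, cutting O1–C2 and the C2–C3 bond of ring C (C2 is the aldehyde carbon of ring B).
- Forward: a C-geranylated, doubly protected ring-A methyl ketone A1 is condensed (Claisen–Schmidt) with the ring-B benzaldehyde A2 to chalcone A3, which is cyclised by base to flavanone A4.
- Turned down because protection of the geranylated triol is expected to leave free the hydroxyl flanked by the chain, so A3 closes to the 8-geranyl series.
- If both ortho hydroxyls are free, both close.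
- The oxa-Michael step is reversible and uncontrolled, so A4 is racemic. Neither of the two real problems is solved, and a resolution would be added at the end.

**Alternative 2:** O1–C2 first, then C4–C4a.
- Forward: phenol 7 is coupled under Mitsunobu conditions, with inversion, to the enantioenriched benzylic carbinol A5, giving aryl ether A6. Saponification and intramolecular Friedel–Crafts acylation would then close ring C.
- Turned down because A5 is a benzylic alcohol with a para oxygen donor. Ionisation under Mitsunobu conditions would erode the configuration and favour elimination to the cinnamate.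
- The acylation needs Brønsted or Lewis acid activation, which the acetals and the geranyl chain of A6 do not tolerate.
- The carbinol itself costs an asymmetric reduction sequence.

**Alternative 3:** C2–H bond, by enantioselective 1,4-reduction of a flavone.
- Forward: flavone A7 (from aldehyde 8 in four further steps by acylation, rearrangement and cyclodehydration) is reduced at C2=C3 with CuH and a chiral bisphosphine, or by asymmetric hydrogenation, to 16.
- Turned down because conjugate reduction of a 2-arylchromone with this electron-rich, tetrasubstituted β-carbon has weak precedent.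
- Hydrogenation catalysts able to reduce it would also attack the geranyl alkenes and the ketone, forcing re-oxidation.
- The route to A7 is longer and includes an acidic cyclodehydration.

Key step: step 9

Remark: C2 is read as S and the C2″=C3″ alkene of the side chain as E from the SMILES string; flavanone numbering is used throughout.

## Route

Step 1
Reactants: 1 resorcinol
Product: 2 1,3-bis(methoxymethoxy)benzene
Conditions: MOMCl (2.5 equiv), i-Pr2NEt (3 equiv), CH2Cl2, 0 °C to rt
Reagents that add atoms: chloromethyl methyl ether (MOMCl), COCCl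
Why: Twofold O-alkylation of the phenols (Williamson-type acetal formation); the two acetal oxygens later act together as the directing groups for metalation.

Step 2
Reactants: 2 1,3-bis(methoxymethoxy)benzene; 3 geranyl bromide [(2E)-1-bromo-3,7-dimethylocta-2,6-diene]
Product: 5 2-[(2E)-3,7-dimethylocta-2,6-dien-1-yl]-1,3-bis(methoxymethoxy)benzene, via aryllithium 4 (not isolated)
Conditions: n-BuLi (1.1 equiv), THF, 0 °C; CuBr·SMe2 (10 mol %), 3 (1.2 equiv), −78 to 0 °C
Reagents that add atoms: none
Why: Directed ortho-metalation should occur only at C2, between the two cooperating acetal groups; copper-assisted allylation at the primary carbon of 3 (attack at the fully substituted γ-carbon is disfavoured) keeps the E alkene.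

Step 3
Reactants: 5 2-[(2E)-3,7-dimethylocta-2,6-dien-1-yl]-1,3-bis(methoxymethoxy)benzene
Product: 7 4-[(2E)-3,7-dimethylocta-2,6-dien-1-yl]-3,5-bis(methoxymethoxy)phenol, via pinacol boronate 6 (not isolated)
Conditions: [Ir(OMe)(cod)]2 (1.5 mol %, cod = 1,5-cyclooctadiene), 4,4′-di-tert-butyl-2,2′-bipyridine (3 mol %), B2pin2 (1.0 equiv), THF, 60 °C; then 30% H2O2, aq. NaOH, 0 °C
Reagents that add atoms: bis(pinacolato)diboron, CC1(C)OB(OC1(C)C)B1OC(C)(C)C(C)(C)O1 (supplies the boryl group of 6 only); hydrogen peroxide, OO (supplies the hydroxyl oxygen of 7)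
Why: Sterically governed iridium-catalysed C–H borylation should select C5, the only ring C–H without an ortho substituent, and the hindered trisubstituted alkenes are poor partners for the iridium boryl species; alkaline peroxide oxidation of the C–B bond proceeds with 1,2-aryl migration and does not epoxidise electron-rich alkenes.

Step 4
Reactants: 7 4-[(2E)-3,7-dimethylocta-2,6-dien-1-yl]-3,5-bis(methoxymethoxy)phenol
Product: 8 3-[(2E)-3,7-dimethylocta-2,6-dien-1-yl]-6-hydroxy-2,4-bis(methoxymethoxy)benzaldehyde
Conditions: MgCl2 (2 equiv), Et3N (4 equiv), (CH2O)n (6 equiv), MeCN, reflux; citric acid work-up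
Reagents that add atoms: paraformaldehyde (as formaldehyde), C=O
Why: Magnesium phenoxide-directed ortho-hydroxymethylation followed by hydride transfer to a second formaldehyde (Casnati–Skattebøl formylation); the two ortho positions of 7 are equivalent and the para position is blocked, and the chelated product resists a second formylation.

Step 5
Reactants: 8 3-[(2E)-3,7-dimethylocta-2,6-dien-1-yl]-6-hydroxy-2,4-bis(methoxymethoxy)benzaldehyde
Product: 9 4-[(2E)-3,7-dimethylocta-2,6-dien-1-yl]-2-(1-hydroxyprop-2-yn-1-yl)-3,5-bis(methoxymethoxy)phenol (racemic carbinol, used crude)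
Conditions: HC≡CMgBr (3 equiv), THF, 0 °C to rt; aq. NH4Cl
Reagents that add atoms: ethynylmagnesium bromide, C#C[Mg]Br
Why: Grignard 1,2-addition to the aldehyde after the first equivalent has deprotonated the phenol; the carbinol centre is racemic and is destroyed in the next step.

Step 6
Reactants: 9 4-[(2E)-3,7-dimethylocta-2,6-dien-1-yl]-2-(1-hydroxyprop-2-yn-1-yl)-3,5-bis(methoxymethoxy)phenol
Product: 11 6-[(2E)-3,7-dimethylocta-2,6-dien-1-yl]-5,7-bis(methoxymethoxy)-4H-chromen-4-one, via ynone 10 (not isolated)
Conditions: MnO2 (10 equiv), CH2Cl2, rt; then K2CO3 (0.2 equiv), acetone, rt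
Reagents that add atoms: none
Why: MnO2 oxidises the benzylic-propargylic alcohol, and the single free phenol then adds to the unsubstituted β-carbon of the terminal ynone (6-endo-dig oxa-Michael addition) to give the chromone; only this oxygen can close, so the chain is fixed at C6.

Step 7
Reactants: 12 3-methoxycatechol (3-methoxybenzene-1,2-diol)
Product: 13 1-methoxy-2,3-bis(methoxymethoxy)benzene
Conditions: MOMCl (2.5 equiv), i-Pr2NEt (3 equiv), CH2Cl2, 0 °C to rt
Reagents that add atoms: chloromethyl methyl ether (MOMCl), COCCl
Why: Twofold O-alkylation of the catechol; the acetals match those of ring A so that one final operation releases all four phenols.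

Step 8
Reactants: 13 1-methoxy-2,3-bis(methoxymethoxy)benzene
Product: 15 [3-methoxy-4,5-bis(methoxymethoxy)phenyl]boronic acid, via pinacol boronate 14 (not isolated)
Conditions: [Ir(OMe)(cod)]2 (1.5 mol %), 4,4′-di-tert-butyl-2,2′-bipyridine (3 mol %), B2pin2 (1.0 equiv), THF, 80 °C; then NaIO4 (3 equiv), NH4OAc (3 equiv), acetone/H2O, rt
Reagents that add atoms: bis(pinacolato)diboron, CC1(C)OB(OC1(C)C)B1OC(C)(C)C(C)(C)O1; water, O
Why: Sterically governed C–H borylation should take place at C5, para to the central oxygen and the only C–H without an ortho substituent; periodate cleaves the liberated pinacol and drives the hydrolysis to the boronic acid at near-neutral pH, where the acetals survive.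

Step 9
Reactants: 11 6-[(2E)-3,7-dimethylocta-2,6-dien-1-yl]-5,7-bis(methoxymethoxy)-4H-chromen-4-one; 15 [3-methoxy-4,5-bis(methoxymethoxy)phenyl]boronic acid
Product: 16 (2S)-6-[(2E)-3,7-dimethylocta-2,6-dien-1-yl]-2-[3-methoxy-4,5-bis(methoxymethoxy)phenyl]-5,7-bis(methoxymethoxy)-2,3-dihydro-4H-chromen-4-one
Conditions: [RhCl(C2H4)2]2 (2.5 mol %), (S)-2,2′-bis[bis(3,4,5-trifluorophenyl)phosphino]-6,6′-dimethoxy-1,1′-biphenyl (5.5 mol %), KOH (10 mol %), 15 (2.0 equiv), toluene/H2O (10:1), 30 °C
Reagents that add atoms: none
Why: The aryl group of 15 is transferred from boron to the hydroxo complex of monovalent rhodium, the C2=C3 bond of 11 inserts into the aryl–rhodium bond with the aryl going to C2, and water protonates the resulting rhodium enolate at C3 and regenerates the hydroxo complex. The closest known reaction type is the Hayashi–Miyaura asymmetric 1,4-addition of arylboronic acids to enones, in its variant for chromones with electron-poor biaryl bisphosphines. No ring is closed; the step forms the C2–C1′ bond between the complete A/C ring system and ring B. The new stereocentre C2 is set by the ligand alone, since 11 is flat and achiral. The (S)-ligand is chosen because the binding model that gives (S)-3-arylcyclohexanones with (S)-biaryl bisphosphines places the aryl group on the corresponding face of C2, which is the 2S face; the antipodal ligand is equally available should the sense have to be inverted. The step needs 1,4- over 1,2-addition and protonation of the enolate faster than β-aryloxide elimination (ring opening); water as proton source, the low temperature allowed by the electron-poor ligand and the electron-rich, fully protected ring A (a poor phenoxide leaving group) should secure this. The trisubstituted alkenes of the chain do not insert into aryl–rhodium bonds and the acetals are stable at this pH. Product 16 is no longer a Michael acceptor and, with O4′ protected and no strong base present, should not epimerise.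

Step 10
Reactants: 16 (2S)-6-[(2E)-3,7-dimethylocta-2,6-dien-1-yl]-2-[3-methoxy-4,5-bis(methoxymethoxy)phenyl]-5,7-bis(methoxymethoxy)-2,3-dihydro-4H-chromen-4-one
Product: 17 (2S)-2-(3,4-dihydroxy-5-methoxyphenyl)-6-[(2E)-3,7-dimethylocta-2,6-dien-1-yl]-5,7-dihydroxy-2,3-dihydro-4H-chromen-4-one (target)
Conditions: 3 M aq. HCl/MeOH (1:5), 45 °C, argon, degassed solvents
Reagents that add atoms: none
Why: Acid-catalysed acetal exchange with methanol should release the four phenols; flavanones are configurationally stable in dilute acid at moderate temperature because ring opening needs base, and acetal cleavage should be faster than protonation of the trisubstituted alkenes.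

## Compound list

1 | resorcinol | Oc1cccc(O)c1 | starting material
2 | 1,3-bis(methoxymethoxy)benzene | COCOc1cccc(OCOC)c1 | intermediate
3 | geranyl bromide, (2E)-1-bromo-3,7-dimethylocta-2,6-diene | CC(C)=CCC/C(C)=C/CBr | starting material
4 | [2,6-bis(methoxymethoxy)phenyl]lithium | [Li]c1c(OCOC)cccc1OCOC | intermediate (not isolated)
5 | 2-[(2E)-3,7-dimethylocta-2,6-dien-1-yl]-1,3-bis(methoxymethoxy)benzene | COCOc1cccc(OCOC)c1C/C=C(\C)CCC=C(C)C | intermediate
6 | 2-{4-[(2E)-3,7-dimethylocta-2,6-dien-1-yl]-3,5-bis(methoxymethoxy)phenyl}-4,4,5,5-tetramethyl-1,3,2-dioxaborolane | COCOc1cc(B2OC(C)(C)C(C)(C)O2)cc(OCOC)c1C/C=C(\C)CCC=C(C)C | intermediate (not isolated)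
7 | 4-[(2E)-3,7-dimethylocta-2,6-dien-1-yl]-3,5-bis(methoxymethoxy)phenol | COCOc1cc(O)cc(OCOC)c1C/C=C(\C)CCC=C(C)C | intermediate
8 | 3-[(2E)-3,7-dimethylocta-2,6-dien-1-yl]-6-hydroxy-2,4-bis(methoxymethoxy)benzaldehyde | COCOc1cc(O)c(C=O)c(OCOC)c1C/C=C(\C)CCC=C(C)C | intermediate
9 | 4-[(2E)-3,7-dimethylocta-2,6-dien-1-yl]-2-(1-hydroxyprop-2-yn-1-yl)-3,5-bis(methoxymethoxy)phenol (racemic) | C#CC(O)c1c(O)cc(OCOC)c(C/C=C(\C)CCC=C(C)C)c1OCOC | intermediate
10 | 1-{3-[(2E)-3,7-dimethylocta-2,6-dien-1-yl]-6-hydroxy-2,4-bis(methoxymethoxy)phenyl}prop-2-yn-1-one | C#CC(=O)c1c(O)cc(OCOC)c(C/C=C(\C)CCC=C(C)C)c1OCOC | intermediate (not isolated)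
11 | 6-[(2E)-3,7-dimethylocta-2,6-dien-1-yl]-5,7-bis(methoxymethoxy)-4H-chromen-4-one | O=c1ccoc2cc(OCOC)c(C/C=C(\C)CCC=C(C)C)c(OCOC)c12 | intermediate
12 | 3-methoxycatechol (3-methoxybenzene-1,2-diol) | COc1cccc(O)c1O | starting material
13 | 1-methoxy-2,3-bis(methoxymethoxy)benzene | COc1cccc(OCOC)c1OCOC | intermediate
14 | 2-[3-methoxy-4,5-bis(methoxymethoxy)phenyl]-4,4,5,5-tetramethyl-1,3,2-dioxaborolane | COc1cc(B2OC(C)(C)C(C)(C)O2)cc(OCOC)c1OCOC | intermediate (not isolated)
15 | [3-methoxy-4,5-bis(methoxymethoxy)phenyl]boronic acid | COc1cc(B(O)O)cc(OCOC)c1OCOC | intermediate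
16 | (2S)-6-[(2E)-3,7-dimethylocta-2,6-dien-1-yl]-2-[3-methoxy-4,5-bis(methoxymethoxy)phenyl]-5,7-bis(methoxymethoxy)-2,3-dihydro-4H-chromen-4-one | COc1cc([C@@H]2CC(=O)c3c(cc(OCOC)c(C/C=C(\C)CCC=C(C)C)c3OCOC)O2)cc(OCOC)c1OCOC | intermediate
17 | (2S)-2-(3,4-dihydroxy-5-methoxyphenyl)-6-[(2E)-3,7-dimethylocta-2,6-dien-1-yl]-5,7-dihydroxy-2,3-dihydro-4H-chromen-4-one | COc1cc([C@@H]2CC(=O)c3c(cc(O)c(C/C=C(\C)CCC=C(C)C)c3O)O2)cc(O)c1O | target

## Step count and least certain steps

Total step count: 10. Longest linear sequence: 8 steps (steps 1 to 6, 9 and 10); steps 7 and 8 form the second branch.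

**Step 9 (key step).**
- What may go wrong: β-aryloxide elimination from the rhodium enolate may compete with protonation and open ring C. Insertion may be slow because C2 of the electron-rich chromone is a weak acceptor and the C4 carbonyl is crowded by the O5 acetal. Protodeboronation of 15 may use up the aryl donor. Facial discrimination may be insufficient.
- Fallback: it gives up the C2–C1′ disconnection and sets out from aldehyde 8. Addition of MeMgBr would give methyl carbinol F1, and MnO2 oxidation the methyl ketone F2. Claisen–Schmidt condensation (KOH, EtOH) with aldehyde F3, made from commercial 3,4-dihydroxy-5-methoxybenzaldehyde and MOMCl, would give chalcone F4. Its single free hydroxyl would close ring C (NaOAc, EtOH, reflux) to racemic flavanone F5, with the chain necessarily on C6. Preparative chromatography on a chiral stationary phase comes back to the route at 16.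

**Step 3.**
- What may go wrong: the iridium hydride and pinacolborane formed during borylation may hydroborate or isomerise the alkenes of the chain, or vinylic C–H bonds may be borylated.
- Fallback: the order is changed so that no alkene is present during C–H borylation. It sets out from 2. Borylation under the same catalyst would give pinacol boronate F6, and oxidation the phenol F7. Silylation (i-Pr3SiCl, imidazole) would give silyl ether F8. Lithiation between the two acetal groups (n-BuLi; the bulky silyl ether shields its own ortho positions) and allylation with 3 would give geranylated silyl ether F9. Bu4NF comes back to the route at 7.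

**Step 6.**
- What may go wrong: the electron-rich carbinol 9 may ionise to an ortho-quinone methide before it is oxidised. MnO2 may oxidise the free phenol. Closure may take the 5-exo course to a methylene benzofuranone.
- Fallback: the chromone is built without an ynone. It sets out from 8 and passes through methyl carbinol F1 and methyl ketone F2, as in the fallback for step 9. Condensation of F2 with N,N-dimethylformamide dimethyl acetal would give enaminone F10. Addition–elimination of the phenol with loss of dimethylamine (cat. AcOH, toluene, 80 °C) comes back to the route at 11.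

**Step 10.**
- What may go wrong: protonation of the C2″=C3″ alkene and capture by O5 or O7 (chroman formation), hydration of the terminal alkene, slow acid-promoted epimerisation at C2 on prolonged heating, and air oxidation of the liberated catechol.
- Fallback: the protecting groups are exchanged before the key step so that the last operation is a buffered desilylation. It sets out from 11 and 12.
  - The acetals of 11 are cleaved at the chromone stage (dilute HCl, MeOH, rt), where no stereocentre exists and a cyclised by-product can be removed. This gives dihydroxychromone F11, which is silylated (t-BuMe2SiOTf, 2,6-lutidine) to bis-silyl chromone F12.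
  - Catechol 12 is silylated (t-BuMe2SiCl, imidazole) to bis-silyl ether F13, then borylated and hydrolysed as in step 8, through pinacol boronate F14, to boronic acid F15.
  - The addition of step 9 applied to F12 and F15 would give tetrasilyl flavanone F16. Et3N·3HF in THF at 0 °C comes back to the route at 17.

## Further compounds

F1 | step 9 | 4-[(2E)-3,7-dimethylocta-2,6-dien-1-yl]-2-(1-hydroxyethyl)-3,5-bis(methoxymethoxy)phenol (racemic) | CC(O)c1c(O)cc(OCOC)c(C/C=C(\C)CCC=C(C)C)c1OCOC
F2 | step 9 | 1-{3-[(2E)-3,7-dimethylocta-2,6-dien-1-yl]-6-hydroxy-2,4-bis(methoxymethoxy)phenyl}ethanone | CC(=O)c1c(O)cc(OCOC)c(C/C=C(\C)CCC=C(C)C)c1OCOC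
F3 | step 9 | 3-methoxy-4,5-bis(methoxymethoxy)benzaldehyde | COc1cc(C=O)cc(OCOC)c1OCOC
F4 | step 9 | (2E)-1-{3-[(2E)-3,7-dimethylocta-2,6-dien-1-yl]-6-hydroxy-2,4-bis(methoxymethoxy)phenyl}-3-[3-methoxy-4,5-bis(methoxymethoxy)phenyl]prop-2-en-1-one | COc1cc(/C=C/C(=O)c2c(O)cc(OCOC)c(C/C=C(\C)CCC=C(C)C)c2OCOC)cc(OCOC)c1OCOC
F5 | step 9 | racemic 6-[(2E)-3,7-dimethylocta-2,6-dien-1-yl]-2-[3-methoxy-4,5-bis(methoxymethoxy)phenyl]-5,7-bis(methoxymethoxy)-2,3-dihydro-4H-chromen-4-one | COc1cc(C2CC(=O)c3c(cc(OCOC)c(C/C=C(\C)CCC=C(C)C)c3OCOC)O2)cc(OCOC)c1OCOC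
F6 | step 3 | 2-[3,5-bis(methoxymethoxy)phenyl]-4,4,5,5-tetramethyl-1,3,2-dioxaborolane | COCOc1cc(B2OC(C)(C)C(C)(C)O2)cc(OCOC)c1
F7 | step 3 | 3,5-bis(methoxymethoxy)phenol | COCOc1cc(O)cc(OCOC)c1
F8 | step 3 | [3,5-bis(methoxymethoxy)phenoxy]tri(propan-2-yl)silane | COCOc1cc(O[Si](C(C)C)(C(C)C)C(C)C)cc(OCOC)c1
F9 | step 3 | {4-[(2E)-3,7-dimethylocta-2,6-dien-1-yl]-3,5-bis(methoxymethoxy)phenoxy}tri(propan-2-yl)silane | COCOc1cc(O[Si](C(C)C)(C(C)C)C(C)C)cc(OCOC)c1C/C=C(\C)CCC=C(C)C
F10 | step 6 | (2E)-3-(dimethylamino)-1-{3-[(2E)-3,7-dimethylocta-2,6-dien-1-yl]-6-hydroxy-2,4-bis(methoxymethoxy)phenyl}prop-2-en-1-one | CN(C)/C=C/C(=O)c1c(O)cc(OCOC)c(C/C=C(\C)CCC=C(C)C)c1OCOC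
F11 | step 10 | 6-[(2E)-3,7-dimethylocta-2,6-dien-1-yl]-5,7-dihydroxy-4H-chromen-4-one | O=c1ccoc2cc(O)c(C/C=C(\C)CCC=C(C)C)c(O)c12
F12 | step 10 | 5,7-bis{[tert-butyl(dimethyl)silyl]oxy}-6-[(2E)-3,7-dimethylocta-2,6-dien-1-yl]-4H-chromen-4-one | O=c1ccoc2cc(O[Si](C)(C)C(C)(C)C)c(C/C=C(\C)CCC=C(C)C)c(O[Si](C)(C)C(C)(C)C)c12
F13 | step 10 | 1-methoxy-2,3-bis{[tert-butyl(dimethyl)silyl]oxy}benzene | COc1cccc(O[Si](C)(C)C(C)(C)C)c1O[Si](C)(C)C(C)(C)C
F14 | step 10 | 2-(3-methoxy-4,5-bis{[tert-butyl(dimethyl)silyl]oxy}phenyl)-4,4,5,5-tetramethyl-1,3,2-dioxaborolane | COc1cc(B2OC(C)(C)C(C)(C)O2)cc(O[Si](C)(C)C(C)(C)C)c1O[Si](C)(C)C(C)(C)C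
F15 | step 10 | (3-methoxy-4,5-bis{[tert-butyl(dimethyl)silyl]oxy}phenyl)boronic acid | COc1cc(B(O)O)cc(O[Si](C)(C)C(C)(C)C)c1O[Si](C)(C)C(C)(C)C
F16 | step 10 | (2S)-5,7-bis{[tert-butyl(dimethyl)silyl]oxy}-2-(3-methoxy-4,5-bis{[tert-butyl(dimethyl)silyl]oxy}phenyl)-6-[(2E)-3,7-dimethylocta-2,6-dien-1-yl]-2,3-dihydro-4H-chromen-4-one | COc1cc([C@@H]2CC(=O)c3c(cc(O[Si](C)(C)C(C)(C)C)c(C/C=C(\C)CCC=C(C)C)c3O[Si](C)(C)C(C)(C)C)O2)cc(O[Si](C)(C)C(C)(C)C)c1O[Si](C)(C)C(C)(C)C
A1 | alternative 1 | 1-{3-[(2E)-3,7-dimethylocta-2,6-dien-1-yl]-2-hydroxy-4,6-bis(methoxymethoxy)phenyl}ethanone | CC(=O)c1c(O)c(C/C=C(\C)CCC=C(C)C)c(OCOC)cc1OCOC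
A2 | alternative 1 | 3-methoxy-4,5-bis(methoxymethoxy)benzaldehyde | COc1cc(C=O)cc(OCOC)c1OCOC
A3 | alternative 1 | (2E)-1-{3-[(2E)-3,7-dimethylocta-2,6-dien-1-yl]-2-hydroxy-4,6-bis(methoxymethoxy)phenyl}-3-[3-methoxy-4,5-bis(methoxymethoxy)phenyl]prop-2-en-1-one | COc1cc(/C=C/C(=O)c2c(O)c(C/C=C(\C)CCC=C(C)C)c(OCOC)cc2OCOC)cc(OCOC)c1OCOC
A4 | alternative 1 | racemic 8-[(2E)-3,7-dimethylocta-2,6-dien-1-yl]-2-[3-methoxy-4,5-bis(methoxymethoxy)phenyl]-5,7-bis(methoxymethoxy)-2,3-dihydro-4H-chromen-4-one | COc1cc(C2CC(=O)c3c(OCOC)cc(OCOC)c(C/C=C(\C)CCC=C(C)C)c3O2)cc(OCOC)c1OCOC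
A5 | alternative 2 | methyl (3R)-3-hydroxy-3-[3-methoxy-4,5-bis(methoxymethoxy)phenyl]propanoate | COC(=O)C[C@@H](O)c1cc(OC)c(OCOC)c(OCOC)c1
A6 | alternative 2 | methyl (3S)-3-{4-[(2E)-3,7-dimethylocta-2,6-dien-1-yl]-3,5-bis(methoxymethoxy)phenoxy}-3-[3-methoxy-4,5-bis(methoxymethoxy)phenyl]propanoate | COC(=O)C[C@H](Oc1cc(OCOC)c(C/C=C(\C)CCC=C(C)C)c(OCOC)c1)c1cc(OC)c(OCOC)c(OCOC)c1
A7 | alternative 3 | 6-[(2E)-3,7-dimethylocta-2,6-dien-1-yl]-2-[3-methoxy-4,5-bis(methoxymethoxy)phenyl]-5,7-bis(methoxymethoxy)-4H-chromen-4-one | COc1cc(-c2cc(=O)c3c(OCOC)c(C/C=C(\C)CCC=C(C)C)c(OCOC)cc3o2)cc(OCOC)c1OCOC
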